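Slowness was my help here: the teal run took hours, so I could read it stage by stage and ask what it meant for the flasks below.

| flask | substrate | partner | catalyst | temperature | remark | time |
|---|---|---|---|---|---|---|
| teal | 20 mM | 1.05 equiv | 20 mol% | 40 °C | run made earlier |  |
| amber | 20 mM | 1.05 equiv | 30 mol% | 40 °C | run made earlier |  |
| Monday's | 20 mM | 1.05 equiv (fed, over 3.0 h) | 20 mol% | 40 °C | all else is in the flask from the start; the feed brings no volume worth counting | 8.0 h |
| Wednesday's | 20 mM (in portions, 3, over 3.0 h) | 1.05 equiv | 20 mol% | 40 °C | first portion at the start, last at 3.0 h | 8.0 h |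
| Saturday's | 20 mM (fed, over 3.0 h) | 1.05 equiv | 20 mol% | 40 °C | all else is in the flask from the start; the feed brings no volume worth counting | 8.0 h |
| Thursday's | 20 mM (fed, over 3.0 h) | 1.05 equiv | 20 mol% |  | the addition at 0 °C, then warmed to 40 °C; the feed brings no volume worth counting | 8.0 h |
| Sunday's | 20 mM | 1.05 equiv | 20 mol% |  | everything together at the start at 0 °C, warmed to 40 °C at 3.0 h | 8.0 h |

- teal (time / h: target / %, substrate / %): 0.417: 23, 71; 0.667: 30, 61; 1.00: 36, 47; 2.00: 38, 31; 3.00: 33, 18; 5.00: 27, 17
- amber (time / min: target / %, substrate / %): 8.00: 14, 84; 15.0: 24, 71; 25.0: 32, 63; 30.0: 39, 55; 40.0: 41, 46; 50.0: 46, 39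

(readings scatter by 1.5 percentage points)

- on the list of suspects stand: substrate + catalyst <-> catalyst + intermediate; target <-> isomer of the product; partner -> decomposed reagent; partner + catalyst + intermediate -> catalyst + target; catalyst <-> dormant form
- the earlier runs do not show what temperature does; that part of a forecast is a guess

- the flask with the highest amount of target, in percent of the substrate charged ("all alike" if they lie within 1.5 percentage points) (Monday's / Wednesday's / Saturday's / Thursday's / Sunday's / all alike)
- final target, as a percentage of the substrate charged, in Monday's
- final target, as a percentage of the substrate charged, in Wednesday's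
- final target, as a percentage of the substrate charged, in Saturday's
- final target, as a percentage of the substrate charged, in Thursday's
- final target, as a percentage of the substrate charged, in Sunday's

In the first instants of teal, with the catalyst held, substrate fell in a pseudo-first-order way to 71 % by 0.417 h, which gave a time constant of 1.22 h. Target and substrate then made up 94.0 % of the charge, so intermediate and isomer together held 6.00 %: partner was taking up intermediate about as it formed.

In the middle, at 2.00 h, that unseen share had grown to 31.0 %, as the decay of partner on the list of suspects would make it.

At the end, substrate read 18 % and then 17 %, two readings that a scatter of 1.5 percentage points could not tell apart, while target read 33 % and then 27 %. From these two readings I assumed that substrate had come close, by 5.00 h, to its balance with intermediate, where catalyst stands on both sides of the step and drops out of the ratio at this temperature.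

The sinking target gave me a rate towards isomer of 0.100 h⁻¹. With 33 % as a fair mean of target over 5.00 h, I put isomer near 16.6 %, and that left about 39.4 % as intermediate. That made 3.32 the stall factor, the points of the charge held outside product for each point of substrate left once substrate has reached that balance. Product, meaning target plus isomer, is then the charge minus this factor times the substrate, which for teal came to 43.6 %.

In Monday's flask the partner is fed over 3.0 h, and the substrate's time constant is shorter, so intermediate would be ready as partner arrived. I expected Monday's to end with substrate below teal's 17 %. My factor gives no figure for target, so the figures that follow are the forecast's.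

The forecast put Monday's highest at 31 % (range 23 % to 39 %), on the ground that feeding partner “spares it from decay while intermediate is present”. For Wednesday's it gave 14 %, for Saturday's 13 %, for Thursday's 26 % and for Sunday's 27 %.

The flasks gave 34.6 % in Monday's, the highest, then 11.1 % in Wednesday's, 9.04 % in Saturday's, 26.7 % in Thursday's and 27.5 % in Sunday's.

    substrate + catalyst ⇌ catalyst + intermediate (K = 2.10, k = 0.0680 M⁻¹ s⁻¹, Ea = 65.0 kJ mol⁻¹, ΔH = −30.0 kJ mol⁻¹)
    target ⇌ isomer of the product (K = 2.10, k = 5.10 × 10⁻⁵ s⁻¹, Ea = 91.0 kJ mol⁻¹, ΔH = −21.0 kJ mol⁻¹)
    partner → decomposed reagent (k = 3.00 × 10⁻⁴ s⁻¹, Ea = 88.0 kJ mol⁻¹)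
    partner + catalyst + intermediate → catalyst + target (k = 81.0 M⁻² s⁻¹, Ea = 43.0 kJ mol⁻¹)
    catalyst ⇌ dormant form (K = 0.400, k = 4.20 × 10⁻⁴ s⁻¹, Ea = 103 kJ mol⁻¹, ΔH = 47.0 kJ mol⁻¹)
    (constants at 40 °C)

Monday's flask ended at 8.00 h with 7.43 % substrate, so the stall factor gave 75.3 % as product, and target plus isomer stood at 77.2 %. Partner, the limiting reagent, stood at 0 %. The neighbour was Monday's flask charged with 2.60 equiv of partner, and it ended with 1.65 % substrate. There the same factor gave 94.5 % as product, and the flask held 42.4 % target beside 52.9 % isomer.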